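The rate constants belong to no real substance; what happens was integrated by code.

Which form holds the most starting material when each flask is stopped, and how much of it? Sunday's, Monday's and Friday's share their charges and differ in stopping time.

| setting | Sunday's | Monday's | Friday's |
|---|---|---|---|
| starting material | 1.2 M | 1.2 M | 1.2 M |
| reagent | 0.600 equiv | 0.600 equiv | 0.600 equiv |
| free catalyst | 0.2 mol% | 0.2 mol% | 0.2 mol% |
| time | 80 min | 120 min | 180 min |

    reagent + free catalyst → catalyst intermediate A (k1 = 0.47 M⁻¹ s⁻¹)
    catalyst intermediate A → catalyst intermediate B (k2 = 5.9 s⁻¹)
    catalyst intermediate B → by-product + catalyst intermediate C (k3 = 0.52 s⁻¹)
    starting material + catalyst intermediate C ⇌ catalyst intermediate D (K4 = 11 M⁻¹, k4 = 0.086 M⁻¹ s⁻¹)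
    catalyst intermediate D → free catalyst + product (k5 = 0.36 s⁻¹)
    crystals ⇌ product, rate k6*(cs6 - [product]) while solid is left; crystals form when [product] > cs6 (cs6 = 0.70 M, k6 = 0.014 s⁻¹)

- for product the crystals are counted in
- as a solid, counted per litre of solution: crystals
- run time (Sunday's): 80 min

- which of these there is most of at the end, counted by the starting material in it, Sunday's (catalyst intermediate D / starting material / product)
- which of these there is most of at the end, counted by the starting material in it, Monday's (catalyst intermediate D / starting material / product)
- which of these there is most of at the end, counted by the starting material in it, Friday's (catalyst intermediate D / starting material / product)
- amount of the one of these that there is most of at the end, in percent of the starting material charged, Sunday's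
- amount of the one of these that there is most of at the end, in percent of the starting material charged, Monday's
- amount of the one of these that there is most of at the end, in percent of the starting material charged, Friday's

We follow one catalyst molecule round its cycle and then one starting material molecule through its fork. Bound as catalyst intermediate D, the starting material can fall back at 0.00782 s⁻¹ or go on to product at 0.36 s⁻¹. Its chance of going on is 97.9%, so nearly all captures count. Each turn spends one reagent and one starting material. The charge of 0.720 M reagent is less than the 1.2 M starting material, which makes reagent the limiting reagent and caps product at 60.0%.

We add up the waits of one turn. The one-way steps take 4.87 s together. At the start, free catalyst waits 2.96 s for reagent, and catalyst intermediate C waits 9.90 s for a capture that counts. That last wait is longer than any other, so we expect catalyst intermediate C to be the resting state. A turn thus starts at 17.7 s, and the two waits stretch as [reagent] and [starting material] fall.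

Summing the waits over the turns, with 0.00240 M catalyst working, turns those stretching waits into logarithms of charge over what remains. Taken to the point where half the starting material has become product, the sum gives 104 min. This is the crossing time: the time these flasks need for product to draw level with starting material. Sunday's stops before it, while Monday's and Friday's stop after it. We therefore call starting material for Sunday's and product for Monday's and Friday's. We stop there and put no figure on the amounts.

The forecast says starting material at 58% for Sunday's, product at 53.9% for Monday's and product at 59.7% for Friday's, holding that “the lead passes from starting material to product between Sunday's and Monday's run times”.

The flask gives starting material at 58.0% for Sunday's, product at 53.9% for Monday's and product at 59.7% for Friday's, as the forecast said. Monday's stops 16.0 min past the crossing time, with 53.9% as product against 46.0% as starting material. Diluting Monday's to 0.72 M starting material, with the same equivalents and loading, lowers the catalyst and both waits' driving concentrations. The crossing time becomes 160 min, later than that flask's stop at 120 min. That flask ends with starting material ahead, at 58.4%.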